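**Retrosynthetic overview**

- The target is a 2,3-trans-3,4-trans tetrahydrofuran: O1, C2 (ring A aryl), C3 (C9H2OH), C4, C5H2, with the benzylic carbinol Ca (ring B aryl) on C4. The strategy rests on C5 being a bare methylene between O1 and C4, directly beside the Ca carbinol.
- The ring B benzyl ether and the ring A and C9 pivalates come off last. Before that, O1–C5, C4–C5 and Ca–O are cut together, which opens the only ring (the tetrahydrofuran, closed in step 10) to a (Z)-homoallylic alcohol, formaldehyde and water.
- The (Z)-alkene comes from an alkyne. The C2–C3 bond and both of its stereocentres come from an anti-selective allenylzinc addition of an enantioenriched ring B arylpropargylic mesylate to O-pivaloylvanillin.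
- The mesylate comes from 4-bromo-2-methoxyphenol and but-3-yne-1,2-diol by Sonogashira coupling, pivaloylation, oxidation and asymmetric transfer hydrogenation.

Key step: step 10

Remark on the chemistry: the tetrahydrofuran locants (O1, C2–C5, C9, Ca) are also used for the open-chain precursors. But-3-yne-1,2-diol is taken as the commercial racemate, so its stereocentre is reset by oxidation and asymmetric reduction.

**Route**

Step 1
Reactants: 1 4-bromo-2-methoxyphenol
Product: 2 1-(benzyloxy)-4-bromo-2-methoxybenzene
Conditions: BnBr, K2CO3, DMF, rt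
Reagents that add atoms: benzyl bromide, BrCc1ccccc1
Why: Williamson etherification of the phenoxide with a benzylic bromide should be clean, and the benzyl ether keeps ring B electron-rich for the later cyclisation.

Step 2
Reactants: 2 1-(benzyloxy)-4-bromo-2-methoxybenzene; 3 but-3-yne-1,2-diol (racemic)
Product: 4 rac-4-[4-(benzyloxy)-3-methoxyphenyl]but-3-yne-1,2-diol
Conditions: PdCl2(PPh3)2 (3 mol%), CuI (5 mol%), Et3N/DMF (1:1), 70 °C
Reagents that add atoms: none
Why: Sonogashira coupling, in which zerovalent palladium inserts into the aryl C–Br bond and the copper acetylide of the terminal alkyne transmetalates, tolerates the free hydroxyl groups, and the racemic carbinol centre is reset in steps 4 and 5.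

Step 3
Reactants: 4 rac-4-[4-(benzyloxy)-3-methoxyphenyl]but-3-yne-1,2-diol
Product: 5 rac-4-[4-(benzyloxy)-3-methoxyphenyl]-2-hydroxybut-3-yn-1-yl pivalate
Conditions: PivCl (1.05 equiv), pyridine, CH2Cl2, −20 to 0 °C
Reagents that add atoms: pivaloyl chloride, CC(C)(C)C(=O)Cl
Why: Selective acylation should occur because the bulky acid chloride reacts much faster at the unhindered primary hydroxyl than at the secondary propargylic one, and a pivalate is slow to migrate in later steps.

Step 4
Reactants: 5 rac-4-[4-(benzyloxy)-3-methoxyphenyl]-2-hydroxybut-3-yn-1-yl pivalate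
Product: 6 4-[4-(benzyloxy)-3-methoxyphenyl]-2-oxobut-3-yn-1-yl pivalate
Conditions: MnO2 (activated, 15 equiv), CH2Cl2, rt
Reagents that add atoms: none
Why: Activated MnO2 oxidises the propargylic alcohol to the ynone under neutral conditions that leave the ester and the benzyl ether alone, which erases the racemic centre.

Step 5
Reactants: 6 4-[4-(benzyloxy)-3-methoxyphenyl]-2-oxobut-3-yn-1-yl pivalate
Product: 7 (S)-4-[4-(benzyloxy)-3-methoxyphenyl]-2-hydroxybut-3-yn-1-yl pivalate
Conditions: Ru[(R,R)-TsDPEN](p-cymene) (base-free 16-electron amido complex, 1 mol%), iPrOH, rt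
Reagents that add atoms: none
Why: Noyori asymmetric transfer hydrogenation of an alkynyl ketone places the alkyne next to the arene ligand, so the (R,R) catalyst, which gives (R)-4-arylbut-3-yn-2-ols from methyl ynones, should give the same spatial arrangement here, named (S) because CH2OPiv outranks the alkynyl carbon.

Step 6
Reactants: 7 (S)-4-[4-(benzyloxy)-3-methoxyphenyl]-2-hydroxybut-3-yn-1-yl pivalate
Product: 8 (S)-4-[4-(benzyloxy)-3-methoxyphenyl]-2-(methylsulfonyloxy)but-3-yn-1-yl pivalate
Conditions: MsCl, Et3N, CH2Cl2, −78 to −40 °C; crude product used at once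
Reagents that add atoms: methanesulfonyl chloride, CS(=O)(=O)Cl
Why: Sulfonylation takes place at oxygen and so retains the carbinol configuration, and the labile arylpropargylic mesylate is carried on without purification.

Step 7
Reactants: 9 vanillin
Product: 10 4-formyl-2-methoxyphenyl pivalate (O-pivaloylvanillin)
Conditions: PivCl, Et3N, DMAP (5 mol%), CH2Cl2, 0 °C to rt
Reagents that add atoms: pivaloyl chloride, CC(C)(C)C(=O)Cl
Why: DMAP-catalysed acylation of the phenol gives the aryl pivalate, which makes ring A electron-poor enough to hold back ionisation of the later C2 carbinol.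

Step 8
Reactants: 8 (S)-4-[4-(benzyloxy)-3-methoxyphenyl]-2-(methylsulfonyloxy)but-3-yn-1-yl pivalate; 10 4-formyl-2-methoxyphenyl pivalate
Product: 12 4-[(1S,2R)-4-[4-(benzyloxy)-3-methoxyphenyl]-1-hydroxy-2-(pivaloyloxymethyl)but-3-yn-1-yl]-2-methoxyphenyl pivalate, via allenylzinc mesylate 11 (not isolated)
Conditions: Pd(OAc)2 (5 mol%), PPh3 (5 mol%), Et2Zn (3 equiv), THF, −78 to −20 °C; then aq NH4Cl
Reagents that add atoms: none
Why: In this Marshall propargylation zerovalent palladium displaces the mesylate in an anti SN2' sense, transmetalation with retention gives the (aS)-allenylzinc 11, and this adds to the aldehyde through a cyclic SE2' transition state on the zinc face with the aldehyde aryl group turned away from CH2OPiv, so that C3 (R) is set by chirality transfer with net inversion and C2 (S) by the anti preference of that transition state.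

Step 9
Reactants: 12 4-[(1S,2R)-4-[4-(benzyloxy)-3-methoxyphenyl]-1-hydroxy-2-(pivaloyloxymethyl)but-3-yn-1-yl]-2-methoxyphenyl pivalate
Product: 13 4-[(1S,2R,3Z)-4-[4-(benzyloxy)-3-methoxyphenyl]-1-hydroxy-2-(pivaloyloxymethyl)but-3-en-1-yl]-2-methoxyphenyl pivalate
Conditions: H2 (1 atm), Pd/CaCO3 poisoned with Pb(OAc)2 (Lindlar catalyst), quinoline, EtOAc, rt
Reagents that add atoms: none
Why: Lindlar semi-hydrogenation adds hydrogen syn across the alkyne on the poisoned palladium surface and should stop at the (Z)-styrene without cleaving the aryl benzyl ether.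

Step 10
Reactants: 13 4-[(1S,2R,3Z)-4-[4-(benzyloxy)-3-methoxyphenyl]-1-hydroxy-2-(pivaloyloxymethyl)but-3-en-1-yl]-2-methoxyphenyl pivalate; 14 formaldehyde (charged as paraformaldehyde)
Product: 17 {(2S,3R,4S)-4-{(S)-[4-(benzyloxy)-3-methoxyphenyl](hydroxy)methyl}-2-[3-methoxy-4-(pivaloyloxy)phenyl]tetrahydrofuran-3-yl}methyl pivalate, via O1=C5H2 oxocarbenium ion 15 (not isolated), via Ca benzylic cation 16 (not isolated)
Conditions: (CH2O)n (5 equiv), Sc(OTf)3 (10 mol%), H2O (10 equiv), MeNO2, 0 °C to rt; then aq NaHCO3
Reagents that add atoms: water, O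
Why: Sc(OTf)3 turns the hemiformal of the C2 hydroxyl into the O1=C5H2 oxocarbenium ion 15, alkene carbon C4 adds to C5 to leave the para-benzyloxybenzylic cation 16 at Ca, and water takes up this cation, so that O1–C5, C4–C5 and Ca–O are made in one operation. The closest known reactions are Prins cyclisations of homoallylic alcohols with aryl-terminated alkenes, which give tetrahydrofurans through an exocyclic benzylic cation, and Prins cyclisations in wet media that end in an alcohol. The tetrahydrofuran closes in a five-membered mode that is endo for the O1=C5 oxocarbenium bond and exo for the C4=Ca alkene. C4 is controlled by A(1,3) strain of the (Z)-alkene: C3–H eclipses the alkene, C2 with its tethered oxocarbenium ion lies over one face and C9 over the other, so C5 is delivered to the face that puts Ca trans to C9 (4S, both ring substituents pseudo-equatorial). Ca is controlled by approach of water anti to the new C4–C5 bond, and if the cation lives long enough to rotate, its A(1,3)-relaxed form (C4–H eclipsing the aryl side) still exposes the same face, flanked by C5H2 and screened on the other side by C3, so both pathways should lead to (S). The step needs C4 and not Ca to be the nucleophilic carbon, which the donor ring B secures by placing the charge at Ca (against tetrahydropyran closure and 2-oxonia-Cope exchange), and it needs the C2 carbinol to stay un-ionised, which the acyl-deactivated ring A and the mild catalytic acid secure.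

Step 11
Reactants: 17 {(2S,3R,4S)-4-{(S)-[4-(benzyloxy)-3-methoxyphenyl](hydroxy)methyl}-2-[3-methoxy-4-(pivaloyloxy)phenyl]tetrahydrofuran-3-yl}methyl pivalate
Product: 18 4-[(2S,3R,4S)-4-{(S)-[4-(benzyloxy)-3-methoxyphenyl](hydroxy)methyl}-3-(hydroxymethyl)tetrahydrofuran-2-yl]-2-methoxyphenol
Conditions: LiAlH4 (3 equiv), THF, 0 °C; then H2O, aq NaOH
Reagents that add atoms: none
Why: Hydride reduction cleaves the aryl pivalate and the hindered primary pivalate alike under non-acidic conditions that cannot ionise the Ca carbinol or the C2–O1 ether, and no stereocentre is touched.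

Step 12
Reactants: 18 4-[(2S,3R,4S)-4-{(S)-[4-(benzyloxy)-3-methoxyphenyl](hydroxy)methyl}-3-(hydroxymethyl)tetrahydrofuran-2-yl]-2-methoxyphenol
Product: 19 4-[(2S,3R,4S)-4-[(S)-hydroxy(4-hydroxy-3-methoxyphenyl)methyl]-3-(hydroxymethyl)tetrahydrofuran-2-yl]-2-methoxyphenol (target)
Conditions: H2 (1 atm), Pd/C (10 wt%), EtOAc/EtOH, rt, stopped after one equivalent of H2
Reagents that add atoms: none
Why: Hydrogenolysis of an aryl benzyl ether over Pd/C in a neutral solvent is much faster than cleavage of the benzylic Ca–OH and C2–O1 bonds, so the ring B phenol should be released without over-reduction.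

**Compound list**

1 | 4-bromo-2-methoxyphenol | COc1cc(Br)ccc1O | starting material
2 | 1-(benzyloxy)-4-bromo-2-methoxybenzene | COc1cc(Br)ccc1OCc1ccccc1 | intermediate
3 | but-3-yne-1,2-diol (racemic) | C#CC(O)CO | starting material
4 | rac-4-[4-(benzyloxy)-3-methoxyphenyl]but-3-yne-1,2-diol | COc1cc(C#CC(O)CO)ccc1OCc1ccccc1 | intermediate
5 | rac-4-[4-(benzyloxy)-3-methoxyphenyl]-2-hydroxybut-3-yn-1-yl pivalate | COc1cc(C#CC(O)COC(=O)C(C)(C)C)ccc1OCc1ccccc1 | intermediate
6 | 4-[4-(benzyloxy)-3-methoxyphenyl]-2-oxobut-3-yn-1-yl pivalate | COc1cc(C#CC(=O)COC(=O)C(C)(C)C)ccc1OCc1ccccc1 | intermediate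
7 | (S)-4-[4-(benzyloxy)-3-methoxyphenyl]-2-hydroxybut-3-yn-1-yl pivalate | COc1cc(C#C[C@@H](COC(=O)C(C)(C)C)O)ccc1OCc1ccccc1 | intermediate
8 | (S)-4-[4-(benzyloxy)-3-methoxyphenyl]-2-(methylsulfonyloxy)but-3-yn-1-yl pivalate | COc1cc(C#C[C@@H](COC(=O)C(C)(C)C)OS(C)(=O)=O)ccc1OCc1ccccc1 | intermediate
9 | vanillin (4-hydroxy-3-methoxybenzaldehyde) | COc1cc(C=O)ccc1O | starting material
10 | 4-formyl-2-methoxyphenyl pivalate | COc1cc(C=O)ccc1OC(=O)C(C)(C)C | intermediate
11 | (aS)-{1-[4-(benzyloxy)-3-methoxyphenyl]-4-(pivaloyloxy)buta-1,2-dien-1-yl}zinc methanesulfonate | CS(=O)(=O)O[Zn]C(c1ccc(OCc2ccccc2)c(OC)c1)=[C@@]=C([H])COC(=O)C(C)(C)C | intermediate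
12 | 4-[(1S,2R)-4-[4-(benzyloxy)-3-methoxyphenyl]-1-hydroxy-2-(pivaloyloxymethyl)but-3-yn-1-yl]-2-methoxyphenyl pivalate | COc1cc(C#C[C@H](COC(=O)C(C)(C)C)[C@H](O)c2ccc(OC(=O)C(C)(C)C)c(OC)c2)ccc1OCc1ccccc1 | intermediate
13 | 4-[(1S,2R,3Z)-4-[4-(benzyloxy)-3-methoxyphenyl]-1-hydroxy-2-(pivaloyloxymethyl)but-3-en-1-yl]-2-methoxyphenyl pivalate | COc1cc(/C=C\[C@H](COC(=O)C(C)(C)C)[C@H](O)c2ccc(OC(=O)C(C)(C)C)c(OC)c2)ccc1OCc1ccccc1 | intermediate
14 | formaldehyde | C=O | starting material
15 | O1=C5H2 oxocarbenium ion on the C2 oxygen of 13 (C2, C3 and the (Z)-alkene as in 13) | COc1cc(/C=C\[C@H](COC(=O)C(C)(C)C)[C@H]([O+]=C)c2ccc(OC(=O)C(C)(C)C)c(OC)c2)ccc1OCc1ccccc1 | intermediate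
16 | Ca benzylic cation of the closed tetrahydrofuran (C2, C3 and C4 as in 17) | COc1cc([CH+][C@@H]2CO[C@H](c3ccc(OC(=O)C(C)(C)C)c(OC)c3)[C@H]2COC(=O)C(C)(C)C)ccc1OCc1ccccc1 | intermediate
17 | {(2S,3R,4S)-4-{(S)-[4-(benzyloxy)-3-methoxyphenyl](hydroxy)methyl}-2-[3-methoxy-4-(pivaloyloxy)phenyl]tetrahydrofuran-3-yl}methyl pivalate | COc1cc([C@@H](O)[C@@H]2CO[C@H](c3ccc(OC(=O)C(C)(C)C)c(OC)c3)[C@H]2COC(=O)C(C)(C)C)ccc1OCc1ccccc1 | intermediate
18 | 4-[(2S,3R,4S)-4-{(S)-[4-(benzyloxy)-3-methoxyphenyl](hydroxy)methyl}-3-(hydroxymethyl)tetrahydrofuran-2-yl]-2-methoxyphenol | COc1cc([C@@H](O)[C@@H]2CO[C@H](c3ccc(O)c(OC)c3)[C@H]2CO)ccc1OCc1ccccc1 | intermediate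
19 | 4-[(2S,3R,4S)-4-[(S)-hydroxy(4-hydroxy-3-methoxyphenyl)methyl]-3-(hydroxymethyl)tetrahydrofuran-2-yl]-2-methoxyphenol | COc1cc([C@@H](O)[C@@H]2CO[C@H](c3ccc(O)c(OC)c3)[C@H]2CO)ccc1O | target

**Step count**

Total: 12 steps. Longest linear sequence: 11 steps (steps 1–6 and 8–12, from 4-bromo-2-methoxyphenol); step 7 is the side branch.

**Steps most likely to fail**

1. Step 10 (key step).
 - What may go wrong: loss of facial control at Ca, because the donor-stabilised cation is long-lived and the product carbinol can re-ionise and equilibrate under the acid. Lesser risks are diversion of the oxocarbenium ion by 2-oxonia-Cope exchange, ionisation at C2, and Friedel–Crafts capture of the cation by ring A.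
 - Fallback for the Ca problem: it sets out from 17 as the Ca-epimer mixture that step 10 delivers. Oxidation with Dess–Martin periodinane (CH2Cl2, NaHCO3) should give the aryl ketone F1, with C2, C3 and C4 untouched. Corey–Bakshi–Shibata reduction with 2-methyl-CBS-oxazaborolidine (enantiomer chosen for the required Ca configuration) and BH3·SMe2 in THF at −20 °C should then deliver hydride under catalyst control (aryl as the large group) to the face that gives the (S)-carbinol, which returns to 17. Substrate control alone (Felkin–Anh attack anti to C3) is expected to favour the (R)-epimer, which is why a reagent-controlled reduction is chosen.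

2. Step 8.
 - What may go wrong: elimination of pivalate from C9 in the allenyl/propargylzinc species, a weaker anti preference with an aromatic aldehyde, ethyl transfer from zinc, and decomposition or racemisation of the labile mesylate before it is consumed.
 - Fallback: it sets out from alcohol 7 and aldehyde 10 and replaces the transient zinc reagent by an isolable boron reagent. Methyl chloroformate and pyridine should give the stable methyl carbonate F2. Copper-catalysed SN2' borylation (CuCl, KOtBu, Xantphos, B2pin2, THF, rt) occurs anti to the leaving group and should give the (aR)-allenylboronate F3, with boron where zinc would sit. Heating F3 with aldehyde 10 in toluene (60–80 °C) goes through the same closed six-membered SE2' transition state and after aqueous work-up should return to 12.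

3. Step 5.
 - What may go wrong: insufficient enantioface discrimination, because the acyloxymethyl group competes with the alkyne for the catalyst pocket, and conjugate addition of 2-propanol to the ynone.
 - Fallback: it sets out from bromide 2 and takes the stereocentre from the chiral pool. Sonogashira coupling under the conditions of step 2 with enantiopure (S)-but-3-yne-1,2-diol F4 should give the (S)-diol F5. Selective pivaloylation as in step 3 then returns to 7, and steps 4 and 5 are dropped.

**Further compounds**

F1 | step 10 | {(2S,3R,4S)-4-[4-(benzyloxy)-3-methoxybenzoyl]-2-[3-methoxy-4-(pivaloyloxy)phenyl]tetrahydrofuran-3-yl}methyl pivalate | COc1cc(C(=O)[C@@H]2CO[C@H](c3ccc(OC(=O)C(C)(C)C)c(OC)c3)[C@H]2COC(=O)C(C)(C)C)ccc1OCc1ccccc1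
F2 | step 8 | (S)-4-[4-(benzyloxy)-3-methoxyphenyl]-2-[(methoxycarbonyl)oxy]but-3-yn-1-yl pivalate | COc1cc(C#C[C@@H](COC(=O)C(C)(C)C)OC(=O)OC)ccc1OCc1ccccc1
F3 | step 8 | (aR)-4-[4-(benzyloxy)-3-methoxyphenyl]-4-(4,4,5,5-tetramethyl-1,3,2-dioxaborolan-2-yl)buta-2,3-dien-1-yl pivalate | CC1(C)OB(OC1(C)C)C(c1ccc(OCc2ccccc2)c(OC)c1)=[C@@]=C([H])COC(=O)C(C)(C)C
F4 | step 5 | (S)-but-3-yne-1,2-diol | C#C[C@@H](CO)O
F5 | step 5 | (S)-4-[4-(benzyloxy)-3-methoxyphenyl]but-3-yne-1,2-diol | COc1cc(C#C[C@@H](CO)O)ccc1OCc1ccccc1
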